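Apart from the 3.8 mol% of G that can hold some of it, the Q that has left the flask either stands as E or has already gone on from E, and this ledger holds at every minute. So the end amount of E depends on when Q left and how much of it has survived since.

common to all: Q 0.050 M (fed, over 12 s); G 3.8 mol%

|  | L | remark | time |
|---|---|---|---|
| Saturday's | 0.47 equiv | run made earlier |  |
| Friday's | 1.6 equiv | run made earlier |  |
| birch | 0.600 equiv |  | 3.0 min |
| ash | 1.00 equiv |  | 3.0 min |
| elm | 1.50 equiv |  | 3.0 min |

| Saturday's: time / min | Saturday's: E / % | Friday's: time / min | Friday's: E / % |
|---|---|---|---|
| 0.667 | 18 | 0.250 | 29 |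
| 1.33 | 17 | 0.417 | 43 |
| 2.00 | 9 | 0.833 | 52 |
| 2.50 | 2 | 1.50 | 24 |
| 3.00 | 5 | 3.00 | 3 |

(scatter of a reading: 1.5 percentage points)

- "hardly changes" means that all values lie within two and a half points (for a concentration: within two and a half percent of the largest)

* amount of E at the end, in percent of the Q charged for birch, ash, elm, in this order
* how the row runs (rises all the way / falls all the way / hardly changes / falls, then rises / rises, then falls)

Survival can be read from Friday's run, taking Q as used up by 1.50 min with L in excess. E falls from 24% there to 3% at 3.00 min, which gives 0.721 min as the tail life, the mean time an E survives once it is formed. It is a reading, and its last point carries a scatter of 1.5 percentage points. From 1.50 min to 3.0 min, E standing at the start of that span keeps 12.5%. Q leaving during the span, counted at its midpoint, keeps 35.4%. The end amount is the sum of the two.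

Two views meet here. The flat view says the tail life is short against the run, so E at the end is a remnant whatever the charge. Saturday's 5% and Friday's 3% lie 2 points apart, so a row between them stays level.

My view is that those two runs, at 0.47 equiv and 1.6 equiv, each have a limiting reagent facing an excess, while ash at 1.00 equiv has neither partner in excess, so Q keeps leaving late. Assuming a second-order rate of about 2.00 min⁻¹ per equivalent, a rough guess of mine and no fit, I estimate that ash loses 10.7% of its Q in that span. Lending ash Friday's 24% of E at the start of the span, I get 6.79%, which is 3.8 points above Friday's end. With the neighbouring ends taken for birch and elm, I commit to a row that rises, then falls.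

The flat view's number is the forecast, 4.5%, 6%, 4%, with the shape "hardly changes": “so the row hardly changes”.

    Z → G + E (k = 3.30 s⁻¹)
    E → X (k = 0.0210 s⁻¹)
    L + G ⇌ D (K = 290 M⁻¹, k = 13.0 M⁻¹ s⁻¹)
    Q + D ⇌ Z (K = 530 M⁻¹, k = 260 M⁻¹ s⁻¹)

The flask gives 4.92%, 8.72% and 4.30%, so the shape is "rises, then falls", and the flat view keeps the outer flasks, birch and elm, 0.62 points apart. In ash, Q stood at 15.2% at 1.50 min and 2.33% at 3.00 min, while in elm it stood at 0% by 1.50 min. With the tail life, ash's 29.5% of E at 1.50 min and that fall of Q give 8.24%. Elm's 28.4% at 1.50 min, with no Q leaving, gives 3.55%, against the flask's 4.30%.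

The numbers in the tables are calculated with constants of no real substance; scatter was added.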